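**Plan**

- **Cuts:** C6–O is traced back to C6–Si. Ring A is then opened at C8a–C8, C7–C8, C5–C6 and C4a–C5. This leaves an aryl-4-pyranone (rings B and C) with a diazoacetyl group on the future C8a, and a silylated methoxyacetylene that supplies C6 and C7. Ring C is cut at one C–O1 bond, C4a–C8a, C3–C4 and C2–C1'.
- **Enabling feature:** ring A has its C5 hydroxyl peri to the C4 carbonyl, a methoxy at C7 meta to that hydroxyl, hydrogen at C8 and a heteroatom at C6, and it shares the C4a=C8a bond with ring C. This is the resorcinol monoether pattern that a vinylketene built on C4a=C8a and a methoxyalkyne produce.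
- **Forward:** ring B is bought as 2,5-dimethoxyphenol. Ring C grows on it by Friedel–Crafts acetylation, two Claisen condensations (ethyl acetate, diethyl oxalate) and acid cyclisation. The ester carbon (future C5) becomes a diazo ketone whose diazo carbon is the future C8. Ring A closes last, followed by silicon-to-boron-to-oxygen exchange at C6 with loss of benzyl.
- **Stereochemistry:** the target has no stereocentre and no stereogenic double bond. Only regiochemistry needs control, and it comes from the polarity of the ynol ether and from the ring oxygen that blocks one side of the pyranone.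

Key step: step 8

Remark: ethereal diazomethane is assumed to be prepared in a separate apparatus from N-methyl-N-nitroso-p-toluenesulfonamide and KOH and used as a solution.

**Step 1**
Reactants: 1 chloroacetaldehyde dimethyl acetal
Product: 3 methoxy(trimethylsilyl)acetylene, via lithium methoxyacetylide 2 (not isolated)
Conditions: LiNEt2 (3.1 equiv, from Et2NH and n-BuLi), THF, 0 °C; TMSCl (2.2 equiv), −78 °C → rt; distillation
Reagents that add atoms: chlorotrimethylsilane, C[Si](C)(C)Cl
Why: The amide base removes methanol and then HCl from the chloroacetal (the classical double β-elimination route to alkoxyacetylenes), a third equivalent metalates the terminal alkyne, and the acetylide is C-silylated by TMSCl.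

**Step 2**
Reactants: 4 2,5-dimethoxyphenol
Product: 5 1-(benzyloxy)-2,5-dimethoxybenzene
Conditions: BnBr, K2CO3, DMF, rt
Reagents that add atoms: benzyl bromide, BrCc1ccccc1
Why: Williamson ether synthesis on the only phenol installs a group that survives the bases and mild acids ahead and falls to BCl3 at the end.

**Step 3**
Reactants: 5 1-(benzyloxy)-2,5-dimethoxybenzene
Product: 6 1-[4-(benzyloxy)-2,5-dimethoxyphenyl]ethanone
Conditions: AcCl (1.2 equiv), SnCl4 (1.2 equiv), CH2Cl2, −20 → 0 °C
Reagents that add atoms: acetyl chloride, CC(=O)Cl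
Why: Friedel–Crafts acylation goes to the carbon para to benzyloxy and ortho to methoxy, the only unhindered site activated by two oxygens (as in 1,2,4-trimethoxybenzene), and SnCl4 in the cold is too mild to dealkylate a benzyl ether that lies para to the new ketone and out of reach of chelation.

**Step 4**
Reactants: 6 1-[4-(benzyloxy)-2,5-dimethoxyphenyl]ethanone
Product: 7 1-[4-(benzyloxy)-2,5-dimethoxyphenyl]butane-1,3-dione
Conditions: NaH (2.5 equiv), EtOAc (5 equiv), THF, 0 °C → reflux; 1 M HCl
Reagents that add atoms: ethyl acetate, CCOC(C)=O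
Why: Crossed Claisen condensation of the methyl ketone enolate with ethyl acetate is driven to completion by deprotonation of the β-diketone.

**Step 5**
Reactants: 7 1-[4-(benzyloxy)-2,5-dimethoxyphenyl]butane-1,3-dione; 8 diethyl oxalate
Product: 10 ethyl 6-[4-(benzyloxy)-2,5-dimethoxyphenyl]-4-oxo-4H-pyran-2-carboxylate, via trioxohexanoate ester 9 (not isolated)
Conditions: NaOEt (2.5 equiv), EtOH, 0 °C → rt; then conc. HCl, EtOH, reflux
Reagents that add atoms: none
Why: Claisen acylation under equilibrating conditions settles at the terminal methyl because the linear trioxo ester is held as its bis-enolate, and acid then closes the 4-pyranone by enol addition and dehydration, the sequence of the chelidonic acid synthesis that is established for aroylacetones.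

**Step 6**
Reactants: 10 ethyl 6-[4-(benzyloxy)-2,5-dimethoxyphenyl]-4-oxo-4H-pyran-2-carboxylate
Product: 11 6-[4-(benzyloxy)-2,5-dimethoxyphenyl]-4-oxo-4H-pyran-2-carboxylic acid
Conditions: LiOH·H2O (1.2 equiv), THF/H2O, 0 °C; 1 M HCl to pH 2
Reagents that add atoms: lithium hydroxide, [Li+].[OH-]
Why: Saponification of an ester activated by the pyranone is fast in the cold, and any ring-opened material re-closes on acidification.

**Step 7**
Reactants: 11 6-[4-(benzyloxy)-2,5-dimethoxyphenyl]-4-oxo-4H-pyran-2-carboxylic acid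
Product: 13 2-[4-(benzyloxy)-2,5-dimethoxyphenyl]-6-(diazoacetyl)-4H-pyran-4-one, via acid chloride 12 (not isolated)
Conditions: (COCl)2, DMF (cat.), CH2Cl2, 0 °C → rt, evaporate; CH2N2 (3 equiv), Et2O/CH2Cl2, 0 °C
Reagents that add atoms: diazomethane, C=[N+]=[N-]
Why: This is the acylation of diazomethane by a heteroaroyl chloride without α-hydrogens (first stage of the Arndt–Eistert sequence, known for chromone-2-carbonyl chlorides), with a second equivalent of diazomethane taking up the HCl.

**Step 8**
Reactants: 13 2-[4-(benzyloxy)-2,5-dimethoxyphenyl]-6-(diazoacetyl)-4H-pyran-4-one; 3 methoxy(trimethylsilyl)acetylene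
Product: 18 2-[4-(benzyloxy)-2,5-dimethoxyphenyl]-5-hydroxy-7-methoxy-6-(trimethylsilyl)-4H-chromen-4-one, via pyranonylketene 14 (not isolated), via cyclobutenone 15 (not isolated), via dienylketene 16 (not isolated), via cyclohexadienone 17 (not isolated)
Conditions: 3 (2.5 equiv), ClCH2CH2Cl (0.05 M, degassed), 450 nm LED, 20 °C until N2 evolution ends; then 80 °C in the dark
Reagents that add atoms: none
Why: Proposed new method: light expels N2 from 13 while the pyranon-2-yl group shifts to the diazo carbon (Wolff rearrangement, C8a–C8), and the electrophilic aldoketene 14 is attacked at its carbonyl carbon by the silicon-bearing carbon of 3 in a [2+2] cycloaddition (C5–C6 and C7–C8) to give cyclobutenone 15. Heating breaks the C5–C8 bond of 15 by reversible conrotatory 4π opening, with silicon on the ketene carbon favouring the open form 16; ring A then closes by thermal disrotatory 6π electrocyclization of the C5=C6–C7=C8–C8a=C4a triene (C4a–C5) to 17, whose C4a–H lies between two carbonyls and enolises at once to the chelated C5 phenol of 18. The closest known reaction type is the Danheiser benzannulation of vinyl, aryl and heteroaryl diazomethyl ketones with alkoxy- and siloxyalkynes; a 4-pyranon-2-yl diazo ketone has not been used, but its C2=C3 bond is only weakly aromatic and should behave like the vinyl cases. The [2+2] regiochemistry is secured twice, because methoxy donation and β-silicon stabilisation both place the developing positive charge on the methoxy-bearing alkyne carbon, so oxygen ends at C7 and silicon at C6. Only C3 of the pyranone (future C4a) can end the triene, since C2 has the ring oxygen on its other side, and only the E form of 16 can close while the other drains back through 15; the step also needs [2+2] rather than direct [4+2] union of 14 with 3, which is the normal periselectivity of vinylketenes toward alkynes. The stereocentres of 15 and 17 are transient and racemic and none remains in 18; 450 nm light reaches only the diazo n–π* band and spares the pyranone and flavone chromophores, cold photolysis followed by hot ring opening keeps phenol 18 away from ketene 14, and a methyl ynol ether has no β-hydrogen for retro-ene loss at 80 °C.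

**Step 9**
Reactants: 18 2-[4-(benzyloxy)-2,5-dimethoxyphenyl]-5-hydroxy-7-methoxy-6-(trimethylsilyl)-4H-chromen-4-one
Product: 19 [5-hydroxy-2-(4-hydroxy-2,5-dimethoxyphenyl)-7-methoxy-4-oxo-4H-chromen-6-yl]boronic acid (crude, carried on at once)
Conditions: BCl3 (5 equiv), C6HMe5 (3 equiv), 2,6-di-tert-butyl-4-methylpyridine (3 equiv), CH2Cl2, −78 → 0 °C; then THF/pH 7 buffer, 0 °C
Reagents that add atoms: boron trichloride, ClB(Cl)Cl; water, O
Why: BCl3 attacks the silicon-bearing C6, which is ortho to two oxygens and para to O1, and loss of Me3SiCl from the β-silyl-stabilised arenium ion gives the aryldichloroborane (ipso-borodesilylation), while BCl3 with pentamethylbenzene as benzyl cation trap is the standard cleavage of aryl benzyl ethers beside aryl methyl ethers, the hindered pyridine binds the HCl released by the C5 phenol so that protodesilylation is held back, and buffered hydrolysis gives the boronic acid.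

**Step 10**
Reactants: 19 [5-hydroxy-2-(4-hydroxy-2,5-dimethoxyphenyl)-7-methoxy-4-oxo-4H-chromen-6-yl]boronic acid
Product: 20 5,6-dihydroxy-2-(4-hydroxy-2,5-dimethoxyphenyl)-7-methoxy-4H-chromen-4-one (target)
Conditions: 30% aq H2O2 (3 equiv), THF/pH 7 phosphate buffer, 0 °C → rt; aq Na2S2O3
Reagents that add atoms: hydrogen peroxide, OO
Why: Hydroperoxide adds to boron and the electron-rich aryl group shifts from boron to oxygen (standard arylboronic acid oxidation), and neutral pH spares the C2=C3 bond and the new 5,6-dihydroxy unit.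

**Compound list**

1 | chloroacetaldehyde dimethyl acetal | COC(CCl)OC | starting material
2 | lithium methoxyacetylide | [Li]C#COC | intermediate
3 | methoxy(trimethylsilyl)acetylene | COC#C[Si](C)(C)C | intermediate
4 | 2,5-dimethoxyphenol | COc1ccc(OC)c(O)c1 | starting material
5 | 1-(benzyloxy)-2,5-dimethoxybenzene | COc1ccc(OC)c(OCc2ccccc2)c1 | intermediate
6 | 1-[4-(benzyloxy)-2,5-dimethoxyphenyl]ethanone | CC(=O)c1cc(OC)c(OCc2ccccc2)cc1OC | intermediate
7 | 1-[4-(benzyloxy)-2,5-dimethoxyphenyl]butane-1,3-dione | CC(=O)CC(=O)c1cc(OC)c(OCc2ccccc2)cc1OC | intermediate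
8 | diethyl oxalate | CCOC(=O)C(=O)OCC | starting material
9 | ethyl 6-[4-(benzyloxy)-2,5-dimethoxyphenyl]-2,4,6-trioxohexanoate | CCOC(=O)C(=O)CC(=O)CC(=O)c1cc(OC)c(OCc2ccccc2)cc1OC | intermediate
10 | ethyl 6-[4-(benzyloxy)-2,5-dimethoxyphenyl]-4-oxo-4H-pyran-2-carboxylate | CCOC(=O)c1cc(=O)cc(-c2cc(OC)c(OCc3ccccc3)cc2OC)o1 | intermediate
11 | 6-[4-(benzyloxy)-2,5-dimethoxyphenyl]-4-oxo-4H-pyran-2-carboxylic acid | OC(=O)c1cc(=O)cc(-c2cc(OC)c(OCc3ccccc3)cc2OC)o1 | intermediate
12 | 6-[4-(benzyloxy)-2,5-dimethoxyphenyl]-4-oxo-4H-pyran-2-carbonyl chloride | ClC(=O)c1cc(=O)cc(-c2cc(OC)c(OCc3ccccc3)cc2OC)o1 | intermediate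
13 | 2-[4-(benzyloxy)-2,5-dimethoxyphenyl]-6-(diazoacetyl)-4H-pyran-4-one | [N-]=[N+]=CC(=O)c1cc(=O)cc(-c2cc(OC)c(OCc3ccccc3)cc2OC)o1 | intermediate
14 | {6-[4-(benzyloxy)-2,5-dimethoxyphenyl]-4-oxo-4H-pyran-2-yl}ketene | O=C=Cc1cc(=O)cc(-c2cc(OC)c(OCc3ccccc3)cc2OC)o1 | intermediate
15 | 4-{6-[4-(benzyloxy)-2,5-dimethoxyphenyl]-4-oxo-4H-pyran-2-yl}-3-methoxy-2-(trimethylsilyl)cyclobut-2-en-1-one (racemic) | COC1=C([Si](C)(C)C)C(=O)C1c1cc(=O)cc(-c2cc(OC)c(OCc3ccccc3)cc2OC)o1 | intermediate
16 | (3E)-4-{6-[4-(benzyloxy)-2,5-dimethoxyphenyl]-4-oxo-4H-pyran-2-yl}-3-methoxy-2-(trimethylsilyl)buta-1,3-dien-1-one (pyranonyl cis to the ketene carbon) | O=C=C([Si](C)(C)C)/C(OC)=C\c1cc(=O)cc(-c2cc(OC)c(OCc3ccccc3)cc2OC)o1 | intermediate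
17 | 2-[4-(benzyloxy)-2,5-dimethoxyphenyl]-7-methoxy-6-(trimethylsilyl)-4aH-chromene-4,5-dione (racemic) | COC1=C([Si](C)(C)C)C(=O)C2C(=O)C=C(c3cc(OC)c(OCc4ccccc4)cc3OC)OC2=C1 | intermediate
18 | 2-[4-(benzyloxy)-2,5-dimethoxyphenyl]-5-hydroxy-7-methoxy-6-(trimethylsilyl)-4H-chromen-4-one | COc1cc2oc(-c3cc(OC)c(OCc4ccccc4)cc3OC)cc(=O)c2c(O)c1[Si](C)(C)C | intermediate
19 | [5-hydroxy-2-(4-hydroxy-2,5-dimethoxyphenyl)-7-methoxy-4-oxo-4H-chromen-6-yl]boronic acid | COc1cc2oc(-c3cc(OC)c(O)cc3OC)cc(=O)c2c(O)c1B(O)O | intermediate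
20 | 5,6-dihydroxy-2-(4-hydroxy-2,5-dimethoxyphenyl)-7-methoxy-4H-chromen-4-one | COc1cc(-c2cc(=O)c3c(O)c(O)c(OC)cc3o2)c(OC)cc1O | target

**Step count**

Total step count: 10. Longest linear sequence: 9 (steps 2 to 10, from 4); step 1 is a one-step side branch.

**Steps most likely to fail**

**Step 8.**
- What may go wrong: the ketene may be consumed by dimerisation or by direct [4+2] union with the alkyne, which would interchange hydroxyl and methoxy. The pyranone double bond may resist the 6π closure. Silicon may be lost by protodesilylation during heating or isolation.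
- Route: the fallback gives up the annulation for classical flavone chemistry, sets out from 5 and returns at 20.
- Aldehyde partner: Vilsmeier–Haack formylation of 5 (POCl3, DMF) gives 4-(benzyloxy)-2,5-dimethoxybenzaldehyde F1.
- Ketone partner: commercial 2,6-dimethoxybenzene-1,4-diol is C-acetylated (AcOH, BF3·OEt2, heat) to 1-(3,6-dihydroxy-2,4-dimethoxyphenyl)ethanone F2. Its unchelated hydroxyl is benzylated (BnBr, K2CO3, acetone) to 1-[3-(benzyloxy)-6-hydroxy-2,4-dimethoxyphenyl]ethanone F3.
- Union: Claisen–Schmidt condensation of F3 with F1 (KOH, EtOH) gives (E)-1-[3-(benzyloxy)-6-hydroxy-2,4-dimethoxyphenyl]-3-[4-(benzyloxy)-2,5-dimethoxyphenyl]prop-2-en-1-one F4.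
- Ring C: I2 (cat.) in DMSO at 130 °C closes and dehydrogenates ring C to 6-(benzyloxy)-2-[4-(benzyloxy)-2,5-dimethoxyphenyl]-5,7-dimethoxy-4H-chromen-4-one F5.
- Deprotection: BCl3 with pentamethylbenzene removes both benzyl groups and, through the C4 carbonyl chelate, the C5 methyl ether, giving 20.

**Step 9.**
- What may go wrong: protonation at C6 may outrun boron attack. The boron chelate at C4/C5 may deactivate ring A so that silicon exchange stalls. Longer exposure may start dealkylation of the methoxy next to the freed ring B oxygen.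
- Route: the fallback replaces electrophilic boron by halogen and palladium chemistry, sets out from 18 and returns at 20.
- ICl (CH2Cl2, −78 °C) effects ipso-iododesilylation to 2-[4-(benzyloxy)-2,5-dimethoxyphenyl]-5-hydroxy-6-iodo-7-methoxy-4H-chromen-4-one F6.
- Miyaura borylation (B2pin2, Pd(dppf)Cl2, KOAc, dioxane, 90 °C) gives 2-[4-(benzyloxy)-2,5-dimethoxyphenyl]-5-hydroxy-7-methoxy-6-(4,4,5,5-tetramethyl-1,3,2-dioxaborolan-2-yl)-4H-chromen-4-one F7.
- NaBO3·4H2O in THF/H2O oxidises it to 2-[4-(benzyloxy)-2,5-dimethoxyphenyl]-5,6-dihydroxy-7-methoxy-4H-chromen-4-one F8.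
- Hydrogenolysis (H2, Pd/C, EtOAc/MeOH) gives 20.

**Step 7.**
- What may go wrong: diazomethane may add as a dipole to the electron-poor C2=C3 bond of the acylpyranone, and oxalyl chloride may chlorinate C4 by way of a chloropyrylium salt.
- Route: the fallback builds the diazo group by diazo transfer instead of acylation, sets out from 11 and returns at 13.
- Activation with carbonyldiimidazole and MeNHOMe·HCl gives 6-[4-(benzyloxy)-2,5-dimethoxyphenyl]-N-methoxy-N-methyl-4-oxo-4H-pyran-2-carboxamide F9.
- MeMgBr (THF, −78 °C) gives 2-acetyl-6-[4-(benzyloxy)-2,5-dimethoxyphenyl]-4H-pyran-4-one F10.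
- LiHMDS and CF3CO2CH2CF3 give crude 1-{6-[4-(benzyloxy)-2,5-dimethoxyphenyl]-4-oxo-4H-pyran-2-yl}-4,4,4-trifluorobutane-1,3-dione F11.
- MsN3, Et3N and H2O in MeCN effect detrifluoroacetylative diazo transfer to 13.

**Further compounds**

F1 | step 8 | 4-(benzyloxy)-2,5-dimethoxybenzaldehyde | O=Cc1cc(OC)c(OCc2ccccc2)cc1OC
F2 | step 8 | 1-(3,6-dihydroxy-2,4-dimethoxyphenyl)ethanone | CC(=O)c1c(O)cc(OC)c(O)c1OC
F3 | step 8 | 1-[3-(benzyloxy)-6-hydroxy-2,4-dimethoxyphenyl]ethanone | CC(=O)c1c(O)cc(OC)c(OCc2ccccc2)c1OC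
F4 | step 8 | (E)-1-[3-(benzyloxy)-6-hydroxy-2,4-dimethoxyphenyl]-3-[4-(benzyloxy)-2,5-dimethoxyphenyl]prop-2-en-1-one | COc1cc(O)c(C(=O)/C=C/c2cc(OC)c(OCc3ccccc3)cc2OC)c(OC)c1OCc1ccccc1
F5 | step 8 | 6-(benzyloxy)-2-[4-(benzyloxy)-2,5-dimethoxyphenyl]-5,7-dimethoxy-4H-chromen-4-one | COc1cc2oc(-c3cc(OC)c(OCc4ccccc4)cc3OC)cc(=O)c2c(OC)c1OCc1ccccc1
F6 | step 9 | 2-[4-(benzyloxy)-2,5-dimethoxyphenyl]-5-hydroxy-6-iodo-7-methoxy-4H-chromen-4-one | COc1cc2oc(-c3cc(OC)c(OCc4ccccc4)cc3OC)cc(=O)c2c(O)c1I
F7 | step 9 | 2-[4-(benzyloxy)-2,5-dimethoxyphenyl]-5-hydroxy-7-methoxy-6-(4,4,5,5-tetramethyl-1,3,2-dioxaborolan-2-yl)-4H-chromen-4-one | COc1cc2oc(-c3cc(OC)c(OCc4ccccc4)cc3OC)cc(=O)c2c(O)c1B1OC(C)(C)C(C)(C)O1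
F8 | step 9 | 2-[4-(benzyloxy)-2,5-dimethoxyphenyl]-5,6-dihydroxy-7-methoxy-4H-chromen-4-one | COc1cc2oc(-c3cc(OC)c(OCc4ccccc4)cc3OC)cc(=O)c2c(O)c1O
F9 | step 7 | 6-[4-(benzyloxy)-2,5-dimethoxyphenyl]-N-methoxy-N-methyl-4-oxo-4H-pyran-2-carboxamide | CON(C)C(=O)c1cc(=O)cc(-c2cc(OC)c(OCc3ccccc3)cc2OC)o1
F10 | step 7 | 2-acetyl-6-[4-(benzyloxy)-2,5-dimethoxyphenyl]-4H-pyran-4-one | CC(=O)c1cc(=O)cc(-c2cc(OC)c(OCc3ccccc3)cc2OC)o1
F11 | step 7 | 1-{6-[4-(benzyloxy)-2,5-dimethoxyphenyl]-4-oxo-4H-pyran-2-yl}-4,4,4-trifluorobutane-1,3-dione | O=C(CC(=O)C(F)(F)F)c1cc(=O)cc(-c2cc(OC)c(OCc3ccccc3)cc2OC)o1
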